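**Assumptions.** The facial sense of each chiral catalyst or reagent is taken from its usual model; if a test reaction showed the opposite sense, the mirror-image ligand would be used. Small atom-contributing inputs (allyl alcohol, methyl vinyl ketone, trimethylsilylacetylene) are numbered as starting materials; silyl halides/triflates, allylMgBr and DMF are treated as reagents.

**Abbreviations.** Ar = 4-(triisopropylsilyloxy)phenyl; TIPS = Si(iPr)3, TES = SiEt3, TBS = Si(tBu)Me2, TMS = SiMe3. Ring numbering as in the target: O1, C2 (aryl), C3, C4 (OH), C5, C6 (arylethyl); Ca is the allylic CH on C3 and Cb the side-chain carbinol.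

## Retrosynthetic overview

1. Target ⇐ global desilylation ⇐ axial C4–OH by bulky-hydride reduction of a 2,6-cis-2,3-trans oxan-4-one.
2. The oxane (the only ring formed) ⇐ silyl enol ether Prins annulation of an acyclic (Z)-enol silane with an aryl aldehyde; this makes O1–C2 and C2–C3 and sets C2 and C3 from C6.
3. The (Z)-enol silane ⇐ Rh-catalysed enantioselective conjugate alkenylation of an acyclic enone with a styryl-zirconium reagent, trapped as the enol silane; this makes the Ca–styryl bond and sets Ca.
4. The enone ⇐ Ru cross-metathesis of two C7 halves, both made from one 3-arylpropanal (methyl vinyl ketone aldol sets C6; allylation sets Cb).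
5. All four aryl groups come from 4-iodophenol TIPS ether by Heck, Sonogashira or formylation.

## Route

**Step 1**
Reactants: 1, 4-iodophenol
Product: 2, (4-iodophenoxy)triisopropylsilane
Conditions: TIPSCl, imidazole, DMF, rt
Reagents that add atoms: TIPSCl, CC(C)[Si](Cl)(C(C)C)C(C)C
Why: Standard phenol silylation; the hindered aryl TIPS ether survives the later Pd, organolithium, Lewis acid and hydride steps and is removed only by fluoride.

**Step 2**
Reactants: 2; 3, allyl alcohol
Product: 4, 3-[4-(triisopropylsilyloxy)phenyl]propanal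
Conditions: Pd(OAc)2 (3 mol %), n-Bu4NCl, NaHCO3, DMF, 45 °C
Reagents that add atoms: none
Why: Jeffery-type Heck reaction; aryl-Pd adds to the terminal alkene carbon and β-hydride elimination toward the carbinol gives the enol, which tautomerises to the aldehyde.

**Step 3**
Reactants: 4; 5, methyl vinyl ketone (excess)
Product: 6, (5S)-5-hydroxy-7-Ar-hept-1-en-3-one
Conditions: (S,S)-ProPhenol (10 mol %), Et2Zn (20 mol %), 4 Å MS, THF, 0 °C
Reagents that add atoms: none
Why: Trost dinuclear-zinc direct aldol of methyl vinyl ketone; the catalyst-bound zinc dienolate adds to one face of the aldehyde to give the (S)-carbinol, the future C6.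

**Step 4**
Reactants: 6
Product: 7, (5S)-5-(triethylsilyloxy)-7-Ar-hept-1-en-3-one
Conditions: TESOTf, 2,6-lutidine, CH2Cl2, −78 °C
Reagents that add atoms: TESOTf, CC[Si](CC)(CC)OS(=O)(=O)C(F)(F)F
Why: O-silylation with a non-nucleophilic base avoids aza-Michael addition and retro-aldol; this oxygen later becomes the ring oxygen.

**Step 5**
Reactants: 4
Product: 8, (3S)-1-Ar-hex-5-en-3-ol
Conditions: (+)-Ipc2BOMe, allylMgBr, Et2O, −78 °C; then 4; NaOH/H2O2
Reagents that add atoms: allylmagnesium bromide, C=CC[Mg]Br
Why: Brown allylboration through a chair Zimmerman–Traxler transition state; the reagent from (−)-α-pinene attacks the Re face to give the (S)-carbinol, the future Cb.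

**Step 6**
Reactants: 8
Product: 9, TBS ether of 8
Conditions: TBSCl, imidazole, DMF, rt
Reagents that add atoms: TBSCl, CC(C)(C)[Si](C)(C)Cl
Why: Routine silylation; the bulky TBS ether stays inert in the later oxocarbenium step and falls with fluoride at the end.

**Step 7**
Reactants: 7; 9 (1.5 equiv)
Product: 10, (3S,6E,9S)-9-(TBS-oxy)-3-(TES-oxy)-1,11-di-Ar-undec-6-en-5-one
Conditions: Hoveyda–Grubbs II (5 mol %), CH2Cl2, 40 °C
Reagents that add atoms: none
Why: Ru-catalysed olefin cross-metathesis of a terminal alkene with a vinyl ketone gives the (E)-enone under thermodynamic control and joins the two halves; existing stereocentres are untouched.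

**Step 8**
Reactants: 2; 11, trimethylsilylacetylene
Product: 12, trimethyl[(4-TIPSO-phenyl)ethynyl]silane
Conditions: PdCl2(PPh3)2 (2 mol %), CuI (4 mol %), Et3N, THF, rt
Reagents that add atoms: none
Why: Sonogashira coupling of an aryl iodide with a terminal alkyne.

**Step 9**
Reactants: 12
Product: 13, (4-ethynylphenoxy)triisopropylsilane
Conditions: K2CO3 (0.2 equiv), MeOH/THF, 0 °C, short reaction time
Reagents that add atoms: none
Why: Carbonate methanolysis cleaves the C(sp)–SiMe3 bond much faster than the hindered aryl O–TIPS ether.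

**Step 10**
Reactants: 2
Product: 14, 4-(triisopropylsilyloxy)benzaldehyde
Conditions: n-BuLi, THF, −78 °C; DMF; aq NH4Cl
Reagents that add atoms: DMF, CN(C)C=O
Why: Iodine–lithium exchange followed by formylation of the aryllithium.

**Step 11**
Reactants: 10; 13
Product: 15, (3S,5Z,7S,9S)-9-(TBS-oxy)-3-(TES-oxy)-5-(TMS-oxy)-7-[(E)-2-Ar-ethenyl]-1,11-di-Ar-undec-5-ene
Conditions: 13, Cp2Zr(H)Cl, THF, rt; then 10, [RhCl((S)-BINAP)]2 (5 mol % Rh), TMSCl (2 equiv), THF, 0 °C to rt; non-aqueous work-up, used crude
Reagents that add atoms: TMSCl, C[Si](C)(C)Cl (Cp2Zr(H)Cl adds only H)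
Why: Proposed new method: Rh(I)/BINAP-catalysed enantioselective conjugate alkenyl-silylation, in which the (E)-alkenylzirconocene from hydrozirconation of 13 transmetalates to Rh–Cl, the alkenyl–Rh inserts the s-cis (E)-enone on the α-si face fixed by (S)-BINAP (sets Ca as S), and Me3SiCl silylates the resulting oxa-π-allyl Rh enolate to release the (Z)-enol silane regiospecifically at C3=C4 (away from the β-silyloxy group, so no E1cB) while regenerating Rh–Cl; the closest known reactions are the Rh/BINAP 1,4-additions of aryl-titanium or aryl-zinc reagents with chlorosilane to give silyl enol ethers and the Rh/BINAP 1,4-addition of alkenylzirconocenes to enones, but the alkenyl-Zr/chlorosilane-turnover combination giving a geometry-defined acyclic enol silane on a polyoxygenated enone has not been shown.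

**Step 12**
Reactants: 15; 14
Product: 16, (2S,3R,6S)-2-Ar-6-(2-Ar-ethyl)-3-[(1E,3S,5S)-5-(TBS-oxy)-1,7-di-Ar-hept-1-en-3-yl]oxan-4-one
Conditions: TMSOTf (0.5–1.0 equiv), 2,6-di-tert-butyl-4-methylpyridine (0.2 equiv), CH2Cl2, −78 °C; pH 7 buffer quench; used directly
Reagents that add atoms: none
Why: Silyl enol ether Prins (oxocarbenium–Mukaiyama) annulation; the unhindered TES ether (not the TBS ether) condenses with 14 to the (E)-aryl oxocarbenium ion, which the enol silane captures through a chair transition state with the C6 chain and aryl equatorial (2,6-cis) and, because the enol silane is Z, the C3 substituent equatorial (2,3-trans), forming the only ring.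

**Step 13**
Reactants: 16
Product: 17, (2S,3S,4S,6S)-oxan-4-ol corresponding to 16 (axial OH)
Conditions: L-Selectride, THF, −78 °C; NaOH/H2O2, 0 °C
Reagents that add atoms: none
Why: Bulky trialkylborohydride reduction; hydride arrives from the equatorial direction of the chair to give the axial C4 alcohol cis to the equatorial C3 substituent, and at −78 °C C3 is not epimerised.

**Step 14**
Reactants: 17
Product: 18, blepharocalyxin C
Conditions: TBAF (7 equiv), AcOH (7 equiv), THF, 0 °C to rt
Reagents that add atoms: none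
Why: Buffered fluoride desilylation removes the four aryl TIPS ethers and the secondary TBS ether without acid, so the electron-rich styrene and the benzylic ether are not ionised.

## Compound list

1 | 4-iodophenol | Oc1ccc(I)cc1 | starting material
2 | (4-iodophenoxy)triisopropylsilane | CC(C)[Si](Oc1ccc(I)cc1)(C(C)C)C(C)C | intermediate
3 | allyl alcohol | C=CCO | starting material
4 | 3-[4-(triisopropylsilyloxy)phenyl]propanal | O=CCCc1ccc(O[Si](C(C)C)(C(C)C)C(C)C)cc1 | intermediate
5 | methyl vinyl ketone | CC(=O)C=C | starting material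
6 | (5S)-5-hydroxy-7-[4-(TIPSO)phenyl]hept-1-en-3-one | C=CC(=O)C[C@@H](O)CCc1ccc(O[Si](C(C)C)(C(C)C)C(C)C)cc1 | intermediate
7 | (5S)-5-(triethylsilyloxy)-7-[4-(TIPSO)phenyl]hept-1-en-3-one | C=CC(=O)C[C@@H](O[Si](CC)(CC)CC)CCc1ccc(O[Si](C(C)C)(C(C)C)C(C)C)cc1 | intermediate
8 | (3S)-1-[4-(TIPSO)phenyl]hex-5-en-3-ol | C=CC[C@@H](O)CCc1ccc(O[Si](C(C)C)(C(C)C)C(C)C)cc1 | intermediate
9 | TBS ether of 8 | C=CC[C@@H](O[Si](C)(C)C(C)(C)C)CCc1ccc(O[Si](C(C)C)(C(C)C)C(C)C)cc1 | intermediate
10 | (3S,6E,9S)-9-(TBS-oxy)-3-(TES-oxy)-1,11-bis[4-(TIPSO)phenyl]undec-6-en-5-one | CC(C)[Si](Oc1ccc(CC[C@H](O[Si](CC)(CC)CC)CC(=O)/C=C/C[C@@H](O[Si](C)(C)C(C)(C)C)CCc2ccc(O[Si](C(C)C)(C(C)C)C(C)C)cc2)cc1)(C(C)C)C(C)C | intermediate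
11 | trimethylsilylacetylene | C#C[Si](C)(C)C | starting material
12 | trimethyl{[4-(TIPSO)phenyl]ethynyl}silane | CC(C)[Si](Oc1ccc(C#C[Si](C)(C)C)cc1)(C(C)C)C(C)C | intermediate
13 | (4-ethynylphenoxy)triisopropylsilane | C#Cc1ccc(O[Si](C(C)C)(C(C)C)C(C)C)cc1 | intermediate
14 | 4-(triisopropylsilyloxy)benzaldehyde | O=Cc1ccc(O[Si](C(C)C)(C(C)C)C(C)C)cc1 | intermediate
15 | (3S,5Z,7S,9S)-enol silane (TMS enol ether at C5, TES ether at C3, TBS ether at C9, (E)-styryl at C7) | CC(C)[Si](Oc1ccc(/C=C/[C@H](C[C@@H](O[Si](C)(C)C(C)(C)C)CCc2ccc(O[Si](C(C)C)(C(C)C)C(C)C)cc2)/C=C(\O[Si](C)(C)C)C[C@@H](O[Si](CC)(CC)CC)CCc2ccc(O[Si](C(C)C)(C(C)C)C(C)C)cc2)cc1)(C(C)C)C(C)C | intermediate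
16 | (2S,3R,6S)-oxan-4-one, side chain (1E,3S,5S), penta-silylated | CC(C)[Si](Oc1ccc(/C=C/[C@H](C[C@@H](O[Si](C)(C)C(C)(C)C)CCc2ccc(O[Si](C(C)C)(C(C)C)C(C)C)cc2)[C@@H]2[C@@H](c3ccc(O[Si](C(C)C)(C(C)C)C(C)C)cc3)O[C@@H](CCc3ccc(O[Si](C(C)C)(C(C)C)C(C)C)cc3)CC2=O)cc1)(C(C)C)C(C)C | intermediate
17 | (2S,3S,4S,6S)-oxan-4-ol, side chain (1E,3S,5S), penta-silylated | CC(C)[Si](Oc1ccc(/C=C/[C@H](C[C@@H](O[Si](C)(C)C(C)(C)C)CCc2ccc(O[Si](C(C)C)(C(C)C)C(C)C)cc2)[C@@H]2[C@@H](c3ccc(O[Si](C(C)C)(C(C)C)C(C)C)cc3)O[C@@H](CCc3ccc(O[Si](C(C)C)(C(C)C)C(C)C)cc3)C[C@@H]2O)cc1)(C(C)C)C(C)C | intermediate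
18 | blepharocalyxin C | Oc1ccc(/C=C/[C@H](C[C@@H](O)CCc2ccc(O)cc2)[C@@H]2[C@@H](c3ccc(O)cc3)O[C@@H](CCc3ccc(O)cc3)C[C@@H]2O)cc1 | target

## Summary

**Total steps:** 14.

**Longest linear sequence:** 9 steps (1, 2, 3, 4, 7, 11, 12, 13, 14; the path through steps 5 and 6 is the same length).

**Steps most likely to fail**

1. **Step 11 (the proposed new Rh conjugate alkenyl-silylation).** Risks are inefficient Zr→Rh/chlorosilane turnover, E/Z leakage in the enol silane (which would erode C3) and incomplete catalyst control at Ca. Fallback with known chemistry: make Ca by an established NHC–Cu-catalysed SN2′ allylic alkenylation, using an (E)-alkenylaluminium from the west homopropargyl ether and the east (E)-allylic phosphate. This gives the (E)-C3=C4 1,4-diene. Close the ring by a classical TFA Prins with 14 (C3 then comes from alkene geometry), invert C4 by Dess–Martin oxidation and L-Selectride reduction, and install the styrene by Heck arylation of the vinyl group with 2.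

2. **Step 12 (silyl enol ether Prins).** Risks are direct intermolecular Mukaiyama aldol, participation of the TBS ether, acid damage to the electron-rich styrene and C3 epimerisation of the product. Fallback: a stepwise ring synthesis, with intermolecular Mukaiyama aldol of 15 with 14, then dehydrative cycloetherification through the p-silyloxybenzylic cation (Re2O7 or catalytic acid), which gives the 2,6-cis ether thermodynamically. C3 epimers would be separated before step 13.

3. **Step 3 (direct methyl vinyl ketone aldol on a linear, enolisable aldehyde).** Risks are aldehyde self-aldol, low ee and polymerisation of the β-hydroxy vinyl ketone. Fallback: auxiliary-controlled acetate aldol of 4 (Nagao N-acetylthiazolidinethione, TiCl4/amine), conversion to the Weinreb amide, TES protection and addition of vinylmagnesium bromide to reach 7.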